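The route rests on cutting the bond between the benzylic CH2 of the two-carbon tether and the guaiacyl ring carbon para to its OH. The key step exploits the fact that this CH2 is the unsubstituted end of a C2 unit on C6 of the oxane ring, two bonds from the nearest stereocentre. It can therefore be carried as a vinyl group. One-pot anti-Markovnikov hydroboration and B-alkyl Suzuki–Miyaura coupling with unprotected 4-bromoguaiacol joins both halves and should release the free natural product directly. The precursor is an all-cis 2-aryl-6-vinyloxan-4-ol. It comes from one Prins cyclisation of O-acetylsyringaldehyde with (R)-hexa-1,5-dien-3-ol, whose single carbinol centre sets the other two.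

Key step: step 4

Assumption: in step 4 both O–H groups of 8 are taken to be borylated by 9-BBN-H alongside the alkene, so three equivalents enter the equation and 10 is written as the tris-boryl compound.

Step 1
Reactants: 1 syringaldehyde (4-hydroxy-3,5-dimethoxybenzaldehyde)
Product: 2 4-formyl-2,6-dimethoxyphenyl acetate (O-acetylsyringaldehyde)
Conditions: Ac2O, pyridine, cat. DMAP, CH2Cl2, 0 °C to rt
Reagents that add atoms: acetic anhydride, CC(=O)OC(C)=O
Why: Simple O-acylation of a phenol; the acetate lowers the donor strength of the ring, so the aldehyde stays electrophilic and the later benzylic C–O bond resists ionisation in acid, and it is removed in the methanolysis that step 3 needs anyway.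

Step 2
Reactants: 3 acrolein; 4 (−)-B-allyldiisopinocampheylborane (commercial pentane solution; both isopinocampheyl groups belong to the (−)-α-pinene series, the one that gives (1S,2S,3S,5R)-(+)-isopinocampheol on oxidation)
Product: 6 (R)-hexa-1,5-dien-3-ol, via diisopinocampheylborinate ester 5 (not isolated)
Conditions: Et2O–pentane, −78 °C; then HOCH2CH2NH2, rt, filtration, distillation
Reagents that add atoms: none
Why: Brown asymmetric allylboration: the allyl group is delivered through a closed chair transition state, the isopinocampheyl groups direct it to the Re face of acrolein in a clean 1,2-addition that sets the (R)-carbinol centre, and ethanolamine frees the alcohol without an oxidant.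

Step 3
Reactants: 2 4-formyl-2,6-dimethoxyphenyl acetate; 6 (R)-hexa-1,5-dien-3-ol
Product: 8 (2R,4R,6S)-2-ethenyl-6-(4-hydroxy-3,5-dimethoxyphenyl)oxan-4-ol (all three substituents cis, equatorial), via oxan-4-yl trifluoroacetate 7 (not isolated)
Conditions: TFA (excess), CH2Cl2, 0 °C to rt; aq NaHCO3 wash; then K2CO3, MeOH, rt
Reagents that add atoms: trifluoroacetic acid, OC(=O)C(F)(F)F
Why: Prins cyclisation: TFA condenses 2 with 6 to an (E)-oxocarbenium ion that closes through a chair with the vinyl and aryl groups equatorial, trifluoroacetate captures the C4 cation from the equatorial side, so the carbinol centre of 6 (its C–O bond is never broken) fixes both new centres in the all-cis array, and K2CO3/MeOH then removes the trifluoroacetyl and aryl acetyl groups together.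

Step 4
Reactants: 8 (2R,4R,6S)-2-ethenyl-6-(4-hydroxy-3,5-dimethoxyphenyl)oxan-4-ol; 9 4-bromo-2-methoxyphenol (4-bromoguaiacol)
Product: 11 (2S,4R,6S)-2-(4-hydroxy-3,5-dimethoxyphenyl)-6-[2-(4-hydroxy-3-methoxyphenyl)ethyl]oxan-4-ol, via tris(9-BBN) adduct 10 (not isolated)
Conditions: 9-BBN-H (3.5 equiv), THF, 0 °C to rt; then 9, Pd(OAc)2/SPhos (5/10 mol %), 3 M aq K3PO4, THF, 60 °C; aq NH4Cl work-up
Reagents that add atoms: 9-borabicyclo[3.3.1]nonane (9-BBN-H), [H]B1C2CCCC1CCC2 (its heavy atoms reach only 10; 11 keeps one hydrogen from it)
Why: 9-BBN-H adds across the only C=C bond of 8 with boron on the terminal carbon, and its excess borylates both O–H groups with loss of H2 to give 10; aqueous phosphate then hydrolyses the two B–O bonds and turns the B-alkyl unit into a hydroxyborate, which hands its primary alkyl group to the arylpalladium(II) bromide formed by oxidative addition of Pd(0)/SPhos into 9, and reductive elimination forms the aryl–CH2 bond. The closest known reaction type is the one-pot hydroboration/B-alkyl Suzuki–Miyaura coupling of a terminal alkene with an aryl bromide. No ring is closed and no stereocentre is created, and the three oxane stereocentres are never bonded to boron or palladium, so they should pass through unchanged. The step needs anti-Markovnikov regioselectivity, secured by the bulk of 9-BBN and the branched oxygen-bearing allylic carbon, and exclusive transfer of the primary alkyl group, secured by the reluctant bridgehead B–C bonds of the bicycle. It also needs reductive elimination to outrun β-hydride elimination, and oxidative addition into an electron-rich bromophenolate, and the bulky electron-rich SPhos ligand is chosen for both. The phenols and the alcohol are only reversibly deprotonated or borylated, so the coupling should release 11 without a deprotection step.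

Compound list
1 | syringaldehyde (4-hydroxy-3,5-dimethoxybenzaldehyde) | COc1cc(C=O)cc(OC)c1O | starting material
2 | 4-formyl-2,6-dimethoxyphenyl acetate | COc1cc(C=O)cc(OC)c1OC(C)=O | intermediate
3 | acrolein | C=CC=O | starting material
4 | (−)-B-allyldiisopinocampheylborane ((−)-α-pinene series) | C=CCB([C@H]1C[C@H]2C[C@@H]([C@@H]1C)C2(C)C)[C@H]1C[C@H]2C[C@@H]([C@@H]1C)C2(C)C | starting material
5 | (R)-hexa-1,5-dien-3-yl diisopinocampheylborinate | C=C[C@H](OB([C@H]1C[C@H]2C[C@@H]([C@@H]1C)C2(C)C)[C@H]1C[C@H]2C[C@@H]([C@@H]1C)C2(C)C)CC=C | intermediate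
6 | (R)-hexa-1,5-dien-3-ol | C=C[C@H](O)CC=C | intermediate
7 | 4-[(2S,4R,6R)-6-ethenyl-4-(trifluoroacetoxy)oxan-2-yl]-2,6-dimethoxyphenyl acetate (all-cis) | C=C[C@H]1C[C@@H](OC(=O)C(F)(F)F)C[C@@H](c2cc(OC)c(OC(C)=O)c(OC)c2)O1 | intermediate
8 | (2R,4R,6S)-2-ethenyl-6-(4-hydroxy-3,5-dimethoxyphenyl)oxan-4-ol (all-cis) | C=C[C@H]1C[C@@H](O)C[C@@H](c2cc(OC)c(O)c(OC)c2)O1 | intermediate
9 | 4-bromo-2-methoxyphenol | COc1cc(Br)ccc1O | starting material
10 | tris(9-BBN) adduct of 8: 9-BBN on the terminal carbon of the former vinyl group, on the C4 oxygen and on the phenol oxygen, (2S,4R,6S)-oxane | C(C[C@H]1C[C@@H](OB2C3CCCC2CCC3)C[C@@H](c2cc(OC)c(OB3C4CCCC3CCC4)c(OC)c2)O1)B1C2CCCC1CCC2 | intermediate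
11 | (2S,4R,6S)-2-(4-hydroxy-3,5-dimethoxyphenyl)-6-[2-(4-hydroxy-3-methoxyphenyl)ethyl]oxan-4-ol | COc1cc(CC[C@H]2C[C@@H](O)C[C@@H](c3cc(OC)c(O)c(OC)c3)O2)ccc1O | target

Total step count: 4.
Longest linear sequence: 3 steps (step 2 or step 1, then step 3, then step 4).

Steps most likely to fail

**Step 4 (key step).** Oxidative addition into the electron-rich bromophenolate may be slow, and the borinate by-products may tie up the base. β-Hydride elimination or protodeboronation of the alkylboron species could then outrun the coupling. The fallback sets out from 8 and 9 and comes back at 11. It makes the same bond without boron, by carbopalladation instead of transmetalation. A Mizoroki–Heck arylation of the vinyl group of 8 with 9 (Pd(OAc)2, P(o-tol)3, K2CO3, DMF, 100 °C) should give the styrene 4-{(E)-2-[(2R,4R,6S)-4-hydroxy-6-(4-hydroxy-3,5-dimethoxyphenyl)oxan-2-yl]ethenyl}-2-methoxyphenol F1. Hydrogenation of its disubstituted alkene (H2, Pd/C, EtOAc, rt, stopped after one equivalent) should then give 11.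

**Step 3.** 2-Oxonia-Cope equilibration with side-chain exchange, or ionisation of the allylic C–O bond of the vinyl carbinol in TFA, may scramble the ring substituents and erode enantiopurity. The fallback sets out from 2 and 4 and comes back at 8. The vinyl group is masked as a silylalkyne, which destabilises a neighbouring cation and the rearranged oxocarbenium ion.
- Commercial 3-(trimethylsilyl)propynal is allylated with 4 as in step 2, to give (R)-1-(trimethylsilyl)hex-5-en-1-yn-3-ol F2.
- Prins cyclisation of F2 with 2 in TFA should give the all-cis 6-(silylethynyl)oxan-4-yl trifluoroacetate F3.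
- K2CO3/MeOH strips the trifluoroacetyl, acetyl and silyl groups, to give (2R,4R,6S)-2-ethynyl-6-(4-hydroxy-3,5-dimethoxyphenyl)oxan-4-ol F4.
- Lindlar semihydrogenation (H2, Pd/CaCO3–Pb, quinoline) returns 8.

**Step 2.** Acrolein may polymerise, the volatile dienol may be lost during separation from the terpene residues, or the facial selectivity may be incomplete. The fallback sets out from 2 and 3 and comes back at 7. The stereodefining allylation is moved to the non-volatile aldehyde 2. Allylboration with allylboronic acid pinacol ester is run under a TRIP-type chiral phosphoric acid of the series that delivers allyl to the Si face. These neutral conditions spare the aryl acetate and should give (S)-4-(1-hydroxybut-3-en-1-yl)-2,6-dimethoxyphenyl acetate F5. Prins cyclisation of F5 with acrolein 3 in TFA then places the controlling centre at the aryl-bearing carbon and should close the same all-cis chair to 7. Compound 7 is methanolysed as in step 3.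

Further compounds
F1 | step 4 | 4-{(E)-2-[(2R,4R,6S)-4-hydroxy-6-(4-hydroxy-3,5-dimethoxyphenyl)oxan-2-yl]ethenyl}-2-methoxyphenol | COc1cc(/C=C/[C@H]2C[C@@H](O)C[C@@H](c3cc(OC)c(O)c(OC)c3)O2)ccc1O
F2 | step 3 | (R)-1-(trimethylsilyl)hex-5-en-1-yn-3-ol | C[Si](C)(C)C#C[C@H](O)CC=C
F3 | step 3 | 4-[(2S,4S,6R)-4-(trifluoroacetoxy)-6-[(trimethylsilyl)ethynyl]oxan-2-yl]-2,6-dimethoxyphenyl acetate (all-cis) | C[Si](C)(C)C#C[C@H]1C[C@@H](OC(=O)C(F)(F)F)C[C@@H](c2cc(OC)c(OC(C)=O)c(OC)c2)O1
F4 | step 3 | (2R,4R,6S)-2-ethynyl-6-(4-hydroxy-3,5-dimethoxyphenyl)oxan-4-ol | C#C[C@H]1C[C@@H](O)C[C@@H](c2cc(OC)c(O)c(OC)c2)O1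
F5 | step 2 | (S)-4-(1-hydroxybut-3-en-1-yl)-2,6-dimethoxyphenyl acetate | C=CC[C@H](O)c1cc(OC)c(OC(C)=O)c(OC)c1
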